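**Strategy.** The pyranone (C) ring of the flavonol holds two neighbouring carbons that both sit at the carbonyl oxidation level: the keto carbon C4 and the oxygen-bearing enol carbon C3, a hidden acyloin. The route cuts C3–C4 and goes back to a dialdehyde whose two formyl carbons are tethered through O1–C2: 2-(2-formyl-3,5-dimethoxyphenoxy)-2-(4-methoxyphenyl)acetaldehyde. A triazolium-derived carbene turns the aryl formyl group into an acyl-anion equivalent that adds to the aliphatic one. This single operation forms C3–C4 and closes the C ring as a 3-hydroxychroman-4-one. Oxidation to the flavonol removes the C2 and C3 centres; demethylation and sulfation of O3, O7 and O4' finish the target.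

Key step: step 5

Assumption: the target is planar and has no stereocentre, so no enantiomer question arises; it is drawn as the free tris(hydrogen sulfate) and is delivered in that form by cold cation exchange of its salt.

**Route**

Step 1
Reactants: 1 methyl 2-(4-methoxyphenyl)acetate
Product: 2 methyl 2-bromo-2-(4-methoxyphenyl)acetate (racemic)
Conditions: NBS (1.05 equiv), AIBN (5 mol%), PhCF3, 80 °C
Reagents that add atoms: N-bromosuccinimide, O=C1CCC(=O)N1Br
Why: Wohl–Ziegler bromination, in which the benzylic C–H flanked by the ester is the weakest C–H and is abstracted selectively, while the non-polar radical medium disfavours ring bromination; the new centre is racemic and is erased in step 6.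

Step 2
Reactants: 2 methyl 2-bromo-2-(4-methoxyphenyl)acetate; 3 2-hydroxy-4,6-dimethoxybenzaldehyde
Product: 4 methyl 2-(2-formyl-3,5-dimethoxyphenoxy)-2-(4-methoxyphenyl)acetate (racemic)
Conditions: K2CO3, DMF, rt → 40 °C
Reagents that add atoms: none
Why: Williamson ether synthesis, in which the phenoxide of 3 displaces the activated benzylic α-bromo ester, which has no β-hydrogen and cannot eliminate, and the mild base leaves the electron-rich formyl group untouched by the ester enolate.

Step 3
Reactants: 4 methyl 2-(2-formyl-3,5-dimethoxyphenoxy)-2-(4-methoxyphenyl)acetate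
Product: 5 2-[2-(hydroxymethyl)-3,5-dimethoxyphenoxy]-2-(4-methoxyphenyl)ethan-1-ol (racemic)
Conditions: LiAlH4 (1.5 equiv), THF, 0 °C; Rochelle salt work-up
Reagents that add atoms: none
Why: Hydride reduction with LiAlH4 takes the ester and the aldehyde to primary alcohols in one operation, the aryl ethers are inert, and the non-acidic work-up protects the electron-rich benzylic alcohol.

Step 4
Reactants: 5 2-[2-(hydroxymethyl)-3,5-dimethoxyphenoxy]-2-(4-methoxyphenyl)ethan-1-ol
Product: 6 2-(2-formyl-3,5-dimethoxyphenoxy)-2-(4-methoxyphenyl)acetaldehyde (racemic)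
Conditions: Dess–Martin periodinane (2.5 equiv), pyridine, CH2Cl2, 0 °C → rt; short filtration, used crude at once
Reagents that add atoms: none
Why: Dess–Martin oxidation converts both primary alcohols to aldehydes at near-neutral pH without over-oxidation, and the absence of a strong amine base avoids enolisation or aldol closure of the C2–H acidic aldehyde.

Step 5
Reactants: 6 2-(2-formyl-3,5-dimethoxyphenoxy)-2-(4-methoxyphenyl)acetaldehyde
Product: 7 3-hydroxy-5,7-dimethoxy-2-(4-methoxyphenyl)chroman-4-one (racemic, 2,3-cis/trans mixture)
Conditions: 2-(pentafluorophenyl)-6,7-dihydro-5H-pyrrolo[2,1-c][1,2,4]triazol-2-ium tetrafluoroborate (15 mol%), i-Pr2NEt (10 mol%), degassed toluene (0.02 M), rt, Ar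
Reagents that add atoms: none
Why: Proposed new method: the triazolylidene adds reversibly to the aryl formyl group (C4), proton transfer gives the enaminol acyl-anion equivalent, and its carbon adds to the α-aryloxy formyl group (C3) before the alkoxide collapses and releases the carbene, so the C3–C4 bond of an α-ketol is formed. The closest known reaction type is the carbene-catalysed intramolecular crossed benzoin of 2-(2-oxoalkoxy)benzaldehydes to 3-hydroxychroman-4-ones; an aldehyde acceptor in place of the ketone has not been shown on this substrate class. The pyranone C ring closes in a 6-exo-trig mode. The new C3 stereocentre is influenced only by the existing C2 centre (aryl pseudo-equatorial, trans expected to be favoured and equilibrated by enolisation), and no control is needed because C2 and C3 both become sp2 in step 6. The step needs acyl-anion formation at the aryl aldehyde, because an enaminol at C3 would expel the O1 aryloxide and cleave the tether, and it needs the benzoin to outpace the 5-exo aldol of the C2–H acidic aldehyde. The substrate supports this through its two ortho oxygens, which favour carbene addition to the aryl formyl group and give a benzylic, more acidic adduct C–H, through the tertiary α-carbon, which shields the aliphatic formyl group from the N-aryl carbene yet leaves it a strongly activated acceptor, and through the electron-rich ring, which makes the aryl formyl group a poor aldol acceptor under sub-stoichiometric weak amine base.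

Step 6
Reactants: 7 3-hydroxy-5,7-dimethoxy-2-(4-methoxyphenyl)chroman-4-one
Product: 9 3-hydroxy-5,7-dimethoxy-2-(4-methoxyphenyl)-4H-chromen-4-one, via chromane-3,4-dione 8 (not isolated)
Conditions: I2 (1.1 equiv), KOAc, AcOH, 100 °C
Reagents that add atoms: none
Why: Iodine-mediated dehydrogenation of a dihydroflavonol, in which the C3–C4 enediol of the ketol is oxidised to dione 8, whose doubly activated C2–H enolises to the aromatic 4-pyranone, so both stereocentres (and any regioisomeric ketol) converge on one flavonol while the aryl methyl ethers survive.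

Step 7
Reactants: 9 3-hydroxy-5,7-dimethoxy-2-(4-methoxyphenyl)-4H-chromen-4-one
Product: 10 kaempferol (3,5,7-trihydroxy-2-(4-hydroxyphenyl)-4H-chromen-4-one)
Conditions: BBr3 (8 equiv), CH2Cl2, −78 °C → rt; MeOH, then H2O
Reagents that add atoms: none
Why: Lewis-acid cleavage of aryl methyl ethers with BBr3, in which bromide attacks each methyl group after boron coordination, the flavonol core tolerates the reagent, and aqueous methanol releases the free hydroxyls.

Step 8
Reactants: 10 kaempferol
Product: 11 kaempferol 3,7,4'-tri-O-sulfate
Conditions: SO3·pyridine (6 equiv), pyridine/DMF, 0 °C → rt; Dowex 50W (H+), H2O, 0 °C; lyophilise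
Reagents that add atoms: sulfur trioxide–pyridine complex, O=S(=O)([O-])[n+]1ccccc1
Why: O-Sulfation with an amine–sulfur trioxide complex should esterify the 7- and 4'-phenols and the enolic 3-OH, whereas the 5-OH is held in a six-membered hydrogen bond to the C4 carbonyl and should stay free at room temperature; cold cation exchange delivers the free acid form.

**Compound list**

1 | methyl 2-(4-methoxyphenyl)acetate | COC(=O)Cc1ccc(OC)cc1 | starting material
2 | methyl 2-bromo-2-(4-methoxyphenyl)acetate (racemic) | COC(=O)C(Br)c1ccc(OC)cc1 | intermediate
3 | 2-hydroxy-4,6-dimethoxybenzaldehyde | O=Cc1c(O)cc(OC)cc1OC | starting material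
4 | methyl 2-(2-formyl-3,5-dimethoxyphenoxy)-2-(4-methoxyphenyl)acetate (racemic) | COC(=O)C(Oc1cc(OC)cc(OC)c1C=O)c1ccc(OC)cc1 | intermediate
5 | 2-[2-(hydroxymethyl)-3,5-dimethoxyphenoxy]-2-(4-methoxyphenyl)ethan-1-ol (racemic) | OCC(Oc1cc(OC)cc(OC)c1CO)c1ccc(OC)cc1 | intermediate
6 | 2-(2-formyl-3,5-dimethoxyphenoxy)-2-(4-methoxyphenyl)acetaldehyde (racemic) | O=CC(Oc1cc(OC)cc(OC)c1C=O)c1ccc(OC)cc1 | intermediate
7 | 3-hydroxy-5,7-dimethoxy-2-(4-methoxyphenyl)chroman-4-one (racemic, 2,3-cis/trans mixture) | O=C1c2c(OC)cc(OC)cc2OC(c2ccc(OC)cc2)C1O | intermediate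
8 | 5,7-dimethoxy-2-(4-methoxyphenyl)chromane-3,4-dione (racemic, not isolated) | O=C1C(=O)c2c(OC)cc(OC)cc2OC1c1ccc(OC)cc1 | intermediate
9 | 3-hydroxy-5,7-dimethoxy-2-(4-methoxyphenyl)-4H-chromen-4-one | O=c1c(O)c(-c2ccc(OC)cc2)oc2cc(OC)cc(OC)c12 | intermediate
10 | kaempferol | O=c1c(O)c(-c2ccc(O)cc2)oc2cc(O)cc(O)c12 | intermediate
11 | kaempferol 3,7,4'-tri-O-sulfate (achiral) | O=c1c(OS(=O)(=O)O)c(-c2ccc(OS(=O)(=O)O)cc2)oc2cc(OS(=O)(=O)O)cc(O)c12 | target

**Step count and risk**

Total step count: 8. Longest linear sequence: 8 steps (1 → 11; 3 enters at step 2).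

Steps most likely to fail:

1. Step 5 (proposed new method). The carbene may be captured by the aliphatic formyl group, after which the enaminol expels the O1 aryloxide and the O1–C2 tether is lost by internal redox cleavage. Base-induced enolisation at C2 may also lead to 5-exo aldol closure before C3–C4 forms. The fallback uses known chemistry and sets out from 6. Reductive pinacol cyclisation with SmI2 (THF, t-BuOH, −78 °C), an established way of closing cis-1,2-diols in six-membered rings from 1,6-dialdehydes by ketyl coupling, should join the two formyl carbons to give 5,7-dimethoxy-2-(4-methoxyphenyl)chromane-3,4-diol F1. IBX in DMSO, which oxidises 1,2-diols to 1,2-diones without glycol cleavage, should then take both carbinols to dione 8. The fallback rejoins the route at 8, which enolises to 9 as in step 6, so that 7 is bypassed.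

2. Step 4. The electron-rich benzylic alcohol may ionise under traces of acid, a hydroxy-aldehyde may close to a lactol and over-oxidise, and the dialdehyde may enolise or hydrate during handling. The fallback sets out from 4 and avoids the diol. The aryl formyl group is masked as its dimethyl acetal (MeOH, HC(OMe)3, cat. PPTS) to give methyl 2-[2-(dimethoxymethyl)-3,5-dimethoxyphenoxy]-2-(4-methoxyphenyl)acetate F2. Partial reduction of the α-aryloxy ester with DIBAL-H (toluene, −78 °C) gives 2-[2-(dimethoxymethyl)-3,5-dimethoxyphenoxy]-2-(4-methoxyphenyl)acetaldehyde F3. Mild hydrolysis of the very labile electron-rich acetal (PPTS, wet acetone, rt) returns to the route at 6.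

3. Step 8. Sulfation may stop short at the enolic 3-OH or run on to the 5-OH, and sulfate may be lost by hydrolysis during acidification and isolation of the very polar product. The fallback sets out from 10 and uses protected sulfate diesters. 2,2,2-Trichloroethyl chlorosulfate (3.3 equiv), Et3N and DMAP in THF should give the neutral, chromatographable kaempferol 3,7,4'-tris(2,2,2-trichloroethyl sulfate) F4. Reductive unmasking with Zn and HCO2NH4 in MeOH, followed by the same cold cation exchange, comes back to the route at 11.

**Further compounds**

F1 | step 5 | 5,7-dimethoxy-2-(4-methoxyphenyl)chromane-3,4-diol (3,4-cis, racemic, C2 epimers) | OC1c2c(OC)cc(OC)cc2OC(c2ccc(OC)cc2)C1O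
F2 | step 4 | methyl 2-[2-(dimethoxymethyl)-3,5-dimethoxyphenoxy]-2-(4-methoxyphenyl)acetate (racemic) | COC(=O)C(Oc1cc(OC)cc(OC)c1C(OC)OC)c1ccc(OC)cc1
F3 | step 4 | 2-[2-(dimethoxymethyl)-3,5-dimethoxyphenoxy]-2-(4-methoxyphenyl)acetaldehyde (racemic) | O=CC(Oc1cc(OC)cc(OC)c1C(OC)OC)c1ccc(OC)cc1
F4 | step 8 | kaempferol 3,7,4'-tris(2,2,2-trichloroethyl sulfate) | O=c1c(OS(=O)(=O)OCC(Cl)(Cl)Cl)c(-c2ccc(OS(=O)(=O)OCC(Cl)(Cl)Cl)cc2)oc2cc(OS(=O)(=O)OCC(Cl)(Cl)Cl)cc(O)c12
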